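**Strategy.** Everything rests on cutting the O1–C8a bond of ring C. The oxygen pattern of ring A is symmetric about the C4a–C7 axis, so the O1–C8a bond and the C5–OH bond are equivalent ortho C–O bonds flanking C4a, and a 2,6-dibromoaryl ketone can deliver both. In one operation, copper-catalysed O-arylation of a 2-methoxy-1,3-diketone enolate closes the pyranone and leaves the second bromide at C5 for later hydroxylation. The precursor is a 1,3-diketone with a 4-benzyloxy-2,6-dibromo-3,5-dimethoxyphenyl ketone (ring A) and a 4-benzyloxy-2,5-dimethoxyphenyl ketone (ring B) flanking a CH(OMe) carbon. It is made by aldol addition and oxidation, which avoids acylation by a doubly ortho-blocked aroyl chloride.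

Key step: step 8

Remark: the aldol adduct and the diketone are carried as stereoisomer and tautomer mixtures, since both carbons concerned end as sp2 atoms of ring C; the Weinreb amide of methoxyacetic acid is taken as a purchasable reagent.

**Step 1**
Reactants: 1 2,5-dimethoxyphenol
Product: 2 2-(benzyloxy)-1,4-dimethoxybenzene
Conditions: BnBr (1.1 equiv), K2CO3 (1.5 equiv), DMF, rt to 60 °C
Reagents that add atoms: benzyl bromide, BrCc1ccccc1
Why: Williamson ether synthesis, in which the phenoxide formed by K2CO3 displaces bromide from benzyl bromide (SN2) and no other nucleophilic site is present.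

**Step 2**
Reactants: 2 2-(benzyloxy)-1,4-dimethoxybenzene
Product: 3 1-(benzyloxy)-4-bromo-2,5-dimethoxybenzene
Conditions: NBS (1.05 equiv), MeCN, 0 °C to rt, dark
Reagents that add atoms: N-bromosuccinimide, O=C1CCC(=O)N1Br
Why: Electrophilic aromatic bromination, which should go to the position para to the benzyloxy group and ortho to a methoxy group, the most activated and least crowded site of this 1,2,4-trialkoxybenzene.

**Step 3**
Reactants: 3 1-(benzyloxy)-4-bromo-2,5-dimethoxybenzene; 4 N,2-dimethoxy-N-methylacetamide
Product: 6 1-(4-benzyloxy-2,5-dimethoxyphenyl)-2-methoxyethan-1-one, via (4-benzyloxy-2,5-dimethoxyphenyl)lithium 5 (not isolated)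
Conditions: n-BuLi (1.05 equiv), THF, −78 °C; then 4 (1.2 equiv), −78 to 0 °C; 1 M HCl quench
Reagents that add atoms: none
Why: Bromine–lithium exchange followed by Weinreb ketone synthesis, in which the chelated tetrahedral adduct holds until the quench so that the aryllithium adds only once; no Lewis acid is needed, so the benzyl ether is not endangered.

**Step 4**
Reactants: 7 syringaldehyde (4-hydroxy-3,5-dimethoxybenzaldehyde)
Product: 8 4-benzyloxy-3,5-dimethoxybenzaldehyde
Conditions: BnBr (1.2 equiv), K2CO3 (1.5 equiv), DMF, 60 °C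
Reagents that add atoms: benzyl bromide, BrCc1ccccc1
Why: Williamson ether synthesis on the only phenol, with the aldehyde inert to carbonate.

**Step 5**
Reactants: 8 4-benzyloxy-3,5-dimethoxybenzaldehyde
Product: 9 4-benzyloxy-2,6-dibromo-3,5-dimethoxybenzaldehyde
Conditions: Br2 (2.5 equiv), NaOAc (3 equiv), AcOH, rt to 55 °C, dark
Reagents that add atoms: bromine, BrBr
Why: Electrophilic aromatic bromination at the only two free ring positions, each ortho to one methoxy group and para to the other, so that double bromination can only give the symmetric 2,6-dibromide; the acetate buffer takes up the HBr that could cleave the benzyl ether.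

**Step 6**
Reactants: 6 1-(4-benzyloxy-2,5-dimethoxyphenyl)-2-methoxyethan-1-one; 9 4-benzyloxy-2,6-dibromo-3,5-dimethoxybenzaldehyde
Product: 11 3-(4-benzyloxy-2,6-dibromo-3,5-dimethoxyphenyl)-1-(4-benzyloxy-2,5-dimethoxyphenyl)-3-hydroxy-2-methoxypropan-1-one (syn/anti mixture, racemic), via lithium Z-enolate 10 (not isolated)
Conditions: LiN(SiMe3)2 (1.1 equiv), THF, −78 °C; then 9, −78 °C; AcOH quench at −78 °C
Reagents that add atoms: none
Why: Aldol addition of the chelated lithium Z-enolate of an α-methoxy ketone to a non-enolisable aldehyde, quenched cold to prevent retro-aldol; the two new stereocentres are left uncontrolled because C3 is erased in step 7 and C2 in step 8.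

**Step 7**
Reactants: 11 3-(4-benzyloxy-2,6-dibromo-3,5-dimethoxyphenyl)-1-(4-benzyloxy-2,5-dimethoxyphenyl)-3-hydroxy-2-methoxypropan-1-one
Product: 12 1-(4-benzyloxy-2,6-dibromo-3,5-dimethoxyphenyl)-3-(4-benzyloxy-2,5-dimethoxyphenyl)-2-methoxypropane-1,3-dione (racemic, keto and enol forms)
Conditions: Dess–Martin periodinane (1.5 equiv), CH2Cl2, 0 °C to rt; aq. NaHCO3 wash
Reagents that add atoms: none
Why: Dess–Martin oxidation of a β-hydroxy ketone to the 1,3-diketone under non-basic conditions, which should leave the retro-aldol pathway closed and the benzyl ethers and aryl bromides untouched.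

**Step 8**
Reactants: 12 1-(4-benzyloxy-2,6-dibromo-3,5-dimethoxyphenyl)-3-(4-benzyloxy-2,5-dimethoxyphenyl)-2-methoxypropane-1,3-dione
Product: 13 7-benzyloxy-2-(4-benzyloxy-2,5-dimethoxyphenyl)-5-bromo-3,6,8-trimethoxy-4H-chromen-4-one
Conditions: CuI (10 mol %), K2CO3 (2 equiv), dry DMF (0.05 M), 100 °C, Ar
Reagents that add atoms: none
Why: K2CO3 removes the proton between the two carbonyl groups and the diketonate binds monovalent copper through oxygen; the C–Br bond ortho to the ring A carbonyl then adds to copper, and C–O reductive elimination joins the enolate oxygen on the ring B side to that carbon, forming O1–C8a. The closest known reaction type is the copper-catalysed intramolecular Ullmann O-arylation of 1-(2-haloaryl)-1,3-diketones to chromones and flavones. Ring C closes as a six-membered pyranone by a 6-exo attack of the enolate oxygen at an sp2 aryl carbon with loss of bromide. No stereocentre is formed, and the racemic CH(OMe) carbon of 12 becomes the sp2 carbon C3. The step needs O-arylation over C-arylation, which the substrate secures because the central carbon could only close a four-membered ring, and it needs no choice between the bromides because the two ortho positions of ring A are equivalent by symmetry. After closure no internal nucleophile is left, so the second bromide should survive at C5, peri to the carbonyl.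

**Step 9**
Reactants: 13 7-benzyloxy-2-(4-benzyloxy-2,5-dimethoxyphenyl)-5-bromo-3,6,8-trimethoxy-4H-chromen-4-one
Product: 14 7-benzyloxy-2-(4-benzyloxy-2,5-dimethoxyphenyl)-5-hydroxy-3,6,8-trimethoxy-4H-chromen-4-one
Conditions: Cu(acac)2 (10 mol %), N,N'-bis(4-hydroxy-2,6-dimethylphenyl)oxalamide (10 mol %), LiOH·H2O (3 equiv), DMSO/H2O 4:1, 80 °C; then 1 M HCl
Reagents that add atoms: lithium hydroxide, [Li+].[OH-]
Why: Copper-catalysed hydroxylation of an aryl bromide (Ullmann-type C–O coupling with hydroxide), helped by the carbonyl peri to C5–Br; the mild temperature and the acidic work-up should protect ring C, or reclose it if hydroxide opens it reversibly.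

**Step 10**
Reactants: 14 7-benzyloxy-2-(4-benzyloxy-2,5-dimethoxyphenyl)-5-hydroxy-3,6,8-trimethoxy-4H-chromen-4-one
Product: 15 5,7-dihydroxy-2-(4-hydroxy-2,5-dimethoxyphenyl)-3,6,8-trimethoxy-4H-chromen-4-one (5,7,4'-trihydroxy-3,6,8,2',5'-pentamethoxyflavone)
Conditions: H2 (1 atm), 10% Pd/C, EtOAc/MeOH, rt
Reagents that add atoms: none
Why: Catalytic hydrogenolysis of both aryl benzyl ethers; the tetrasubstituted C2=C3 bond, the ketone and the methyl ethers should not be reduced under these conditions, and no aryl bromide is left to be lost.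

**Compound list**
1 | 2,5-dimethoxyphenol | COc1ccc(OC)c(O)c1 | starting material
2 | 2-(benzyloxy)-1,4-dimethoxybenzene | COc1ccc(OC)c(OCc2ccccc2)c1 | intermediate
3 | 1-(benzyloxy)-4-bromo-2,5-dimethoxybenzene | COc1cc(Br)c(OC)cc1OCc1ccccc1 | intermediate
4 | N,2-dimethoxy-N-methylacetamide | COCC(=O)N(C)OC | starting material
5 | (4-benzyloxy-2,5-dimethoxyphenyl)lithium (not isolated) | [Li]c1cc(OC)c(OCc2ccccc2)cc1OC | intermediate
6 | 1-(4-benzyloxy-2,5-dimethoxyphenyl)-2-methoxyethan-1-one | COCC(=O)c1cc(OC)c(OCc2ccccc2)cc1OC | intermediate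
7 | syringaldehyde (4-hydroxy-3,5-dimethoxybenzaldehyde) | COc1cc(C=O)cc(OC)c1O | starting material
8 | 4-benzyloxy-3,5-dimethoxybenzaldehyde | COc1cc(C=O)cc(OC)c1OCc1ccccc1 | intermediate
9 | 4-benzyloxy-2,6-dibromo-3,5-dimethoxybenzaldehyde | COc1c(Br)c(C=O)c(Br)c(OC)c1OCc1ccccc1 | intermediate
10 | lithium (Z)-1-(4-benzyloxy-2,5-dimethoxyphenyl)-2-methoxyethen-1-olate (not isolated) | [Li+].CO/C=C(\[O-])c1cc(OC)c(OCc2ccccc2)cc1OC | intermediate
11 | 3-(4-benzyloxy-2,6-dibromo-3,5-dimethoxyphenyl)-1-(4-benzyloxy-2,5-dimethoxyphenyl)-3-hydroxy-2-methoxypropan-1-one (syn/anti mixture, racemic) | COc1cc(C(=O)C(OC)C(O)c2c(Br)c(OC)c(OCc3ccccc3)c(OC)c2Br)c(OC)cc1OCc1ccccc1 | intermediate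
12 | 1-(4-benzyloxy-2,6-dibromo-3,5-dimethoxyphenyl)-3-(4-benzyloxy-2,5-dimethoxyphenyl)-2-methoxypropane-1,3-dione (racemic) | COc1cc(C(=O)C(OC)C(=O)c2c(Br)c(OC)c(OCc3ccccc3)c(OC)c2Br)c(OC)cc1OCc1ccccc1 | intermediate
13 | 7-benzyloxy-2-(4-benzyloxy-2,5-dimethoxyphenyl)-5-bromo-3,6,8-trimethoxy-4H-chromen-4-one | COc1cc(-c2oc3c(OC)c(OCc4ccccc4)c(OC)c(Br)c3c(=O)c2OC)c(OC)cc1OCc1ccccc1 | intermediate
14 | 7-benzyloxy-2-(4-benzyloxy-2,5-dimethoxyphenyl)-5-hydroxy-3,6,8-trimethoxy-4H-chromen-4-one | COc1cc(-c2oc3c(OC)c(OCc4ccccc4)c(OC)c(O)c3c(=O)c2OC)c(OC)cc1OCc1ccccc1 | intermediate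
15 | 5,7-dihydroxy-2-(4-hydroxy-2,5-dimethoxyphenyl)-3,6,8-trimethoxy-4H-chromen-4-one | COc1cc(-c2oc3c(OC)c(O)c(OC)c(O)c3c(=O)c2OC)c(OC)cc1O | target

**Total step count:** 10
**Longest linear sequence:** 8 steps (steps 1, 2, 3, 6, 7, 8, 9, 10 from 2,5-dimethoxyphenol); the ring A branch from syringaldehyde is 7 steps.

**Steps most likely to fail**

1. Step 8. Oxidative addition at the crowded, electron-rich C–Br bond may be slow, so that retro-Claisen cleavage of the diketone by carbonate or loss of bromine by reduction takes over on long heating. The fallback sets out from 12 and comes back at 13. It changes the metal and the mechanism of C–O bond formation, not the disconnection, which is fixed. A palladium-catalysed intramolecular enolate O-arylation would be used, with Pd2(dba)3, DPEphos and Cs2CO3 in toluene at 90 °C. Zerovalent palladium inserts into C–Br, and C–O reductive elimination from the oxygen-bound palladium enolate closes the ring. This is the known way to benzofurans from 2-bromoaryl ketones. No new compound is made on this way (entry F0).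

2. Step 9. Hydroxide may add at C2 and fragment ring C, or the catalyst may stall through chelation by the 5-hydroxychromone that forms. The fallback sets out from 13 and comes back at 15. Ullmann methoxylation with NaOMe and CuI in DMF/MeOH at 100 °C would give 7-benzyloxy-2-(4-benzyloxy-2,5-dimethoxyphenyl)-3,5,6,8-tetramethoxy-4H-chromen-4-one F1. BCl3 with pentamethylbenzene in CH2Cl2 at −78 to 0 °C would then cleave the peri 5-methyl ether, through its six-membered chelate with the C4 carbonyl, together with both benzyl ethers. This gives the target directly and replaces steps 9 and 10.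

3. Step 5. The second bromination may stall on the deactivated monobromo aldehyde, and forcing it may bring loss of the benzyl ether or oxidation of the formyl group. The fallback sets out from 8 and comes back at 9. Reduction with NaBH4 in MeOH would give (4-benzyloxy-3,5-dimethoxyphenyl)methanol F2, whose ring is no longer deactivated. Double bromination with NBS (2.2 equiv) in MeCN would give (4-benzyloxy-2,6-dibromo-3,5-dimethoxyphenyl)methanol F3. Oxidation with Dess–Martin periodinane in CH2Cl2 would return aldehyde 9.

**Further compounds**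
F0 | step 8 | none | none
F1 | step 9 | 7-benzyloxy-2-(4-benzyloxy-2,5-dimethoxyphenyl)-3,5,6,8-tetramethoxy-4H-chromen-4-one | COc1cc(-c2oc3c(OC)c(OCc4ccccc4)c(OC)c(OC)c3c(=O)c2OC)c(OC)cc1OCc1ccccc1
F2 | step 5 | (4-benzyloxy-3,5-dimethoxyphenyl)methanol | COc1cc(CO)cc(OC)c1OCc1ccccc1
F3 | step 5 | (4-benzyloxy-2,6-dibromo-3,5-dimethoxyphenyl)methanol | COc1c(Br)c(CO)c(Br)c(OC)c1OCc1ccccc1
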